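The route rests on cutting the C8–ring D bond, the one bond common to six-membered ring C and the seven-membered ring; its ring-D carbon is para to the ring-D oxygen and C8 is benzylic to ring B, para to a ring-B oxygen. Without it the skeleton is an eleven-membered metacyclophane with a Z C7=C8 stilbene and the C9 stereocentre. Acid protonates C7; the ring-B-stabilised C8 cation is trapped across the ring by the inner ring-D carbon, closing both rings and setting C8 under control of C9. The precursor carries methyl ethers on rings A, B and D but tosylates on pendant ring E, so that ring cannot compete as a nucleophile.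

Key step: step 12

Labels: ring A is the resorcinol-type ring, ring B the catechol ring fused to the seven-membered ring, ring C the six-membered carbocycle between rings A and D, ring D the central mono-oxygenated ring, ring E the catechol ring hanging from C9. C7 is the CH2 on ring A, C8 the CH between rings B and D, C9 the CH bearing ring E, C10 the CH2 on ring D. With these labels the target is (8S,9R); the C8 and C9 hydrogens are cis on the seven-membered ring.

Design remarks:
(a) As a dimethoxyphenyl group, ring E would sit on the face of ring B opposite to ring D, and its carbon para to oxygen could trap the C8 cation through a six-membered transition state (9,10-dihydroanthracene). Ring E is therefore carried as a bis(tosylate) from the start and unmasked after the key step.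
(b) Ring B carries chlorine, not bromine, so that this position stays silent through the radical coupling and the first palladium coupling and is addressed only in step 10.

Assumption: 2-chloro-4,5-dimethoxybenzaldehyde, 4-bromocatechol and 3-methoxyphenylmagnesium bromide (THF solution) are taken as catalogue compounds.

Step 1
Reactants: 1 2-chloro-4,5-dimethoxybenzaldehyde
Product: 2 tert-butyl (E)-3-(2-chloro-4,5-dimethoxyphenyl)prop-2-enoate
Conditions: (EtO)2P(O)CH2CO2t-Bu, NaH, THF, 0 °C to rt
Reagents that add atoms: tert-butyl diethylphosphonoacetate, CCOP(=O)(OCC)CC(=O)OC(C)(C)C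
Why: Horner–Wadsworth–Emmons olefination of an aromatic aldehyde with a stabilised phosphonate anion reliably gives the E-cinnamate, and the tert-butyl ester is chosen because acid can remove it later without touching aryl sulfonates.

Step 2
Reactants: 3 4-bromobenzene-1,2-diol (4-bromocatechol)
Product: 4 4-bromo-1,2-phenylene bis(4-methylbenzenesulfonate)
Conditions: TsCl (2.2 equiv), Et3N, DMAP (cat.), CH2Cl2, 0 °C to rt
Reagents that add atoms: p-toluenesulfonyl chloride, Cc1ccc(cc1)S(=O)(=O)Cl
Why: Sulfonylation of both phenols under amine base is routine and installs the electron-withdrawing, acid-stable groups that keep ring E from acting as a Friedel–Crafts nucleophile in step 12.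

Step 3
Reactants: 4 4-bromo-1,2-phenylene bis(4-methylbenzenesulfonate)
Product: 5 4-(4,4,5,5-tetramethyl-1,3,2-dioxaborolan-2-yl)-1,2-phenylene bis(4-methylbenzenesulfonate)
Conditions: B2pin2, Pd(dppf)Cl2 (cat.), KOAc, 1,4-dioxane, 90 °C
Reagents that add atoms: bis(pinacolato)diboron, CC1(C)OB(OC1(C)C)B1OC(C)(C)C(C)(C)O1
Why: Miyaura borylation converts the aryl bromide into the pinacol boronate, and the dppf–palladium catalyst does not insert into aryl sulfonate C–O bonds under these conditions.

Step 4
Reactants: 2 tert-butyl (E)-3-(2-chloro-4,5-dimethoxyphenyl)prop-2-enoate; 5 4-(4,4,5,5-tetramethyl-1,3,2-dioxaborolan-2-yl)-1,2-phenylene bis(4-methylbenzenesulfonate)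
Product: 6 tert-butyl (3R)-3-(2-chloro-4,5-dimethoxyphenyl)-3-[3,4-bis(tosyloxy)phenyl]propanoate
Conditions: [RhCl(C2H4)2]2 (cat.), chiral diene Ph-bod* (2,5-diphenylbicyclo[2.2.2]octa-2,5-diene, the antipode that gives 9R), K3PO4, 1,4-dioxane/H2O, 50 °C
Reagents that add atoms: none
Why: In this Hayashi–Miyaura rhodium-catalysed asymmetric 1,4-arylation of a β-aryl enoate the chiral diene–rhodium aryl species inserts the cinnamate on one enantiotopic face, and the ligand antipode that delivers ring E to the Si face of the β-carbon is used so that C9 is formed R, the aryl chloride and the sulfonates being inert to the rhodium catalyst.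

Step 5
Reactants: 6 tert-butyl (3R)-3-(2-chloro-4,5-dimethoxyphenyl)-3-[3,4-bis(tosyloxy)phenyl]propanoate
Product: 7 (3R)-3-(2-chloro-4,5-dimethoxyphenyl)-3-[3,4-bis(tosyloxy)phenyl]propanoic acid
Conditions: CF3CO2H, CH2Cl2, rt
Reagents that add atoms: none
Why: Acidolysis of the tert-butyl ester with loss of isobutene frees the acid without base, so the sulfonates and the C9 centre are untouched, and no ring of 6 offers an unhindered activated position for tert-butylation.

Step 6
Reactants: 7 (3R)-3-(2-chloro-4,5-dimethoxyphenyl)-3-[3,4-bis(tosyloxy)phenyl]propanoic acid; 8 3-methoxyphenylmagnesium bromide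
Product: 11 4-[(1R)-1-(2-chloro-4,5-dimethoxyphenyl)-2-(3-methoxyphenyl)ethyl]-1,2-phenylene bis(4-methylbenzenesulfonate), via N-acyloxyphthalimide ester 9 (not isolated), via (3-methoxyphenyl)zinc chloride 10 (not isolated)
Conditions: N-hydroxyphthalimide, DIC, DMAP (cat.), CH2Cl2, rt; solvent exchange to THF; 10 (from 8 and ZnCl2, THF, 0 °C), Fe(acac)3 (cat.), 1,2-bis(diphenylphosphino)benzene (cat.), rt
Reagents that add atoms: none
Why: In this iron-catalysed decarboxylative Negishi-type coupling of a redox-active ester, single-electron reduction of 9 releases CO2 and the primary C10 radical, which is captured at iron and joined to the aryl group of 10, while the iron–bisphosphine catalyst activates neither the aryl chloride nor the aryl sulfonates and C9, β to the radical, keeps its configuration.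

Step 7
Reactants: 11 4-[(1R)-1-(2-chloro-4,5-dimethoxyphenyl)-2-(3-methoxyphenyl)ethyl]-1,2-phenylene bis(4-methylbenzenesulfonate)
Product: 12 4-[(1R)-1-(2-chloro-4,5-dimethoxyphenyl)-2-[3-methoxy-5-(4,4,5,5-tetramethyl-1,3,2-dioxaborolan-2-yl)phenyl]ethyl]-1,2-phenylene bis(4-methylbenzenesulfonate)
Conditions: B2pin2, [Ir(OMe)(cod)]2 (cat.), 4,4'-di-tert-butyl-2,2'-bipyridine (cat.), THF, 80 °C
Reagents that add atoms: bis(pinacolato)diboron, CC1(C)OB(OC1(C)C)B1OC(C)(C)C(C)(C)O1
Why: Iridium-catalysed aromatic C–H borylation is governed by sterics and should select the one C–H of 11 that has no ortho substituent, the ring-D position meta to both the methoxy group and C10, since every other aromatic C–H is flanked by a substituent.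

Step 8
Reactants: 13 2-bromo-3,5-dimethoxybenzaldehyde
Product: 14 2-bromo-1-ethenyl-3,5-dimethoxybenzene
Conditions: Ph3PCH3Br, KOtBu, THF, 0 °C to rt
Reagents that add atoms: methyltriphenylphosphonium bromide, C[P+](c1ccccc1)(c1ccccc1)c1ccccc1.[Br-]
Why: Wittig methylenation of the aromatic aldehyde with the non-stabilised ylide gives the styrene that carries C7, and the aryl bromide is inert to the ylide.

Step 9
Reactants: 12 ring-D pinacol boronate from step 7; 14 2-bromo-1-ethenyl-3,5-dimethoxybenzene
Product: 15 4-[(1R)-1-(2-chloro-4,5-dimethoxyphenyl)-2-(6'-ethenyl-2',4',5-trimethoxybiphenyl-3-yl)ethyl]-1,2-phenylene bis(4-methylbenzenesulfonate)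
Conditions: Pd(dppf)Cl2 (cat.), K3PO4, 1,4-dioxane/H2O, 90 °C
Reagents that add atoms: none
Why: Suzuki–Miyaura coupling joins rings D and A, because the dppf–palladium catalyst inserts into the aryl bromide of 14 but not into the electron-rich aryl chloride or the sulfonates of 12, so only the wanted biaryl bond forms.

Step 10
Reactants: 15 ring-B chloride, ring-A styrene from step 9
Product: 16 4-[(1R)-1-(2-ethenyl-4,5-dimethoxyphenyl)-2-(6'-ethenyl-2',4',5-trimethoxybiphenyl-3-yl)ethyl]-1,2-phenylene bis(4-methylbenzenesulfonate)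
Conditions: Bu3SnCH=CH2, Pd(P(t-Bu)3)2 (cat.), CsF, 1,4-dioxane, 100 °C
Reagents that add atoms: tributyl(vinyl)stannane, C=C[Sn](CCCC)(CCCC)CCCC
Why: Stille coupling with the P(t-Bu)3–palladium catalyst, which activates electron-rich aryl chlorides in preference to aryl sulfonates, replaces the ring-B chlorine by the vinyl group whose inner carbon becomes C8.

Step 11
Reactants: 16 bis-styrene from step 10
Product: 17 (9R,Z)-macrocyclic stilbene: eleven-membered ring made of ring A–C7H=C8H–ring B (Z), ring B–C9H(ring E)–C10H2–ring D and the ring D–ring A biaryl bond; five methyl ethers on rings A, B and D, two tosylates on ring E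
Conditions: second-generation Grubbs catalyst RuCl2(PCy3)(H2IMes)(=CHPh) (cat.), toluene (1 mM), 80 °C, argon sparge
Reagents that add atoms: none
Why: Ring-closing metathesis of the two styrenes with loss of ethylene closes the eleven-membered ring, and only a Z alkene can be spanned by the two ortho-phenylene units and the meta-linked ring D, so the ring dictates the geometry.

Step 12
Reactants: 17 (9R,Z)-macrocyclic stilbene, pentamethyl ether bis(tosylate)
Product: 18 (8S,9R)-pentamethyl ether ring-E bis(tosylate) of the target, with the C8–ring D bond, ring C and the seven-membered ring in place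
Conditions: CF3SO3H (0.2 equiv), (CF3)2CHOH/CH2Cl2 (2 mM), −20 to 0 °C
Reagents that add atoms: none
Why: Proposed new method: CF3SO3H protonates the Z-alkene at C7, because only the C8 cation is conjugated with a para oxygen (the ring-B methoxy group para to the carbon that bears C8, whereas both ring-A methoxy groups are meta to the carbon that bears C7), and the inner ring-D carbon, para to the ring-D methoxy group and held across the eleven-membered ring, adds to the cation and then loses its proton, so the acid is regenerated. The closest known reaction type is the acid-promoted intramolecular Friedel–Crafts alkylation of open-chain 4-alkoxystilbenes through p-alkoxybenzyl cations; what is untested is its transannular use in an eleven-membered biaryl cyclophane. The single new C8–ring D bond closes ring C in a 6-exo-trig and the seven-membered ring in a 7-endo-trig sense with respect to the quinone-methide-like cation, as one transannular 1,6-closure. C8 is set by C9 through allylic-type strain: the C9–H bond lies in the ring-B plane next to C8, so C10 with ring D and ring E flank opposite faces of ring B, ring D can only add to the face on which C10 lies, and the two-ring topology then forces the C8 hydrogen inward, cis to the C9 hydrogen (8S from 9R). The selectivity needed is the choice of the arene carbon, and the substrate secures it: the two outer activated ring-D carbons could reach C8 only through a four- or five-atom para bridge, ring E is deactivated by its sulfonates (as a dimethoxyphenyl ring its carbon para to oxygen would close a 9,10-dihydroanthracene from the opposite face and would also favour hydride transfer from C9), and ring C does not exist beforehand, so proton loss from the cation can only return the stilbene. High dilution in (CF3)2CHOH keeps the electron-rich ring A of a second molecule from intercepting the cation.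

Step 13
Reactants: 18 (8S,9R)-pentamethyl ether ring-E bis(tosylate) of the target
Product: 19 (8S,9R)-pentamethyl ether of the target with free ring-E catechol
Conditions: KOH, 1,4-dioxane/H2O, 90 °C, argon; then aq. HCl
Reagents that add atoms: none
Why: Alkaline hydrolysis of the aryl sulfonates by hydroxide attack at sulfur frees the ring-E catechol, while the methyl ethers and the all-carbon stereocentres C8 and C9 are inert to aqueous base.

Step 14
Reactants: 19 (8S,9R)-pentamethyl ether of the target with free ring-E catechol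
Product: 20 CNP0306974.2, the (8S,9R)-heptaphenol
Conditions: BBr3 (excess), CH2Cl2, −78 °C to rt; then H2O
Reagents that add atoms: none
Why: Lewis-acid ether cleavage, in which BBr3 complexes each aryl methyl ether and bromide removes the methyl group by SN2 attack, is the standard global demethylation of polyphenol methyl ethers and does not touch C8 or C9.

Compound list
1 | 2-chloro-4,5-dimethoxybenzaldehyde | COc1cc(Cl)c(C=O)cc1OC | starting material
2 | tert-butyl (E)-3-(2-chloro-4,5-dimethoxyphenyl)prop-2-enoate | COc1cc(Cl)c(/C=C/C(=O)OC(C)(C)C)cc1OC | intermediate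
3 | 4-bromobenzene-1,2-diol | Oc1ccc(Br)cc1O | starting material
4 | 4-bromo-1,2-phenylene bis(4-methylbenzenesulfonate) | Cc1ccc(cc1)S(=O)(=O)Oc1ccc(Br)cc1OS(=O)(=O)c1ccc(C)cc1 | intermediate
5 | 4-(4,4,5,5-tetramethyl-1,3,2-dioxaborolan-2-yl)-1,2-phenylene bis(4-methylbenzenesulfonate) | Cc1ccc(cc1)S(=O)(=O)Oc1ccc(cc1OS(=O)(=O)c1ccc(C)cc1)B1OC(C)(C)C(C)(C)O1 | intermediate
6 | tert-butyl (3R)-3-(2-chloro-4,5-dimethoxyphenyl)-3-[3,4-bis(tosyloxy)phenyl]propanoate | COc1cc(Cl)c(cc1OC)[C@H](CC(=O)OC(C)(C)C)c1ccc(OS(=O)(=O)c2ccc(C)cc2)c(OS(=O)(=O)c2ccc(C)cc2)c1 | intermediate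
7 | (3R)-3-(2-chloro-4,5-dimethoxyphenyl)-3-[3,4-bis(tosyloxy)phenyl]propanoic acid | COc1cc(Cl)c(cc1OC)[C@H](CC(=O)O)c1ccc(OS(=O)(=O)c2ccc(C)cc2)c(OS(=O)(=O)c2ccc(C)cc2)c1 | intermediate
8 | 3-methoxyphenylmagnesium bromide | COc1cccc([Mg]Br)c1 | starting material
9 | 1,3-dioxoisoindolin-2-yl (3R)-3-(2-chloro-4,5-dimethoxyphenyl)-3-[3,4-bis(tosyloxy)phenyl]propanoate (N-acyloxyphthalimide ester of 7) | COc1cc(Cl)c(cc1OC)[C@H](CC(=O)ON1C(=O)c2ccccc2C1=O)c1ccc(OS(=O)(=O)c2ccc(C)cc2)c(OS(=O)(=O)c2ccc(C)cc2)c1 | intermediate
10 | (3-methoxyphenyl)zinc chloride | COc1cccc([Zn]Cl)c1 | intermediate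
11 | 4-[(1R)-1-(2-chloro-4,5-dimethoxyphenyl)-2-(3-methoxyphenyl)ethyl]-1,2-phenylene bis(4-methylbenzenesulfonate) | COc1cccc(C[C@@H](c2cc(OC)c(OC)cc2Cl)c2ccc(OS(=O)(=O)c3ccc(C)cc3)c(OS(=O)(=O)c3ccc(C)cc3)c2)c1 | intermediate
12 | 4-[(1R)-1-(2-chloro-4,5-dimethoxyphenyl)-2-[3-methoxy-5-(4,4,5,5-tetramethyl-1,3,2-dioxaborolan-2-yl)phenyl]ethyl]-1,2-phenylene bis(4-methylbenzenesulfonate) | COc1cc(B2OC(C)(C)C(C)(C)O2)cc(C[C@@H](c2cc(OC)c(OC)cc2Cl)c2ccc(OS(=O)(=O)c3ccc(C)cc3)c(OS(=O)(=O)c3ccc(C)cc3)c2)c1 | intermediate
13 | 2-bromo-3,5-dimethoxybenzaldehyde | COc1cc(OC)c(Br)c(C=O)c1 | starting material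
14 | 2-bromo-1-ethenyl-3,5-dimethoxybenzene | COc1cc(OC)c(Br)c(C=C)c1 | intermediate
15 | 4-[(1R)-1-(2-chloro-4,5-dimethoxyphenyl)-2-(6'-ethenyl-2',4',5-trimethoxybiphenyl-3-yl)ethyl]-1,2-phenylene bis(4-methylbenzenesulfonate) | COc1cc(-c2c(OC)cc(OC)cc2C=C)cc(C[C@@H](c2cc(OC)c(OC)cc2Cl)c2ccc(OS(=O)(=O)c3ccc(C)cc3)c(OS(=O)(=O)c3ccc(C)cc3)c2)c1 | intermediate
16 | 4-[(1R)-1-(2-ethenyl-4,5-dimethoxyphenyl)-2-(6'-ethenyl-2',4',5-trimethoxybiphenyl-3-yl)ethyl]-1,2-phenylene bis(4-methylbenzenesulfonate) | COc1cc(-c2c(OC)cc(OC)cc2C=C)cc(C[C@@H](c2cc(OC)c(OC)cc2C=C)c2ccc(OS(=O)(=O)c3ccc(C)cc3)c(OS(=O)(=O)c3ccc(C)cc3)c2)c1 | intermediate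
17 | (9R,Z)-macrocyclic stilbene, eleven-membered metacyclophane, pentamethyl ether (rings A, B, D) and ring-E bis(tosylate) | COc1cc(OC)c2c(c1)/C=C\c3cc(OC)c(OC)cc3[C@@H](c4ccc(OS(=O)(=O)c6ccc(C)cc6)c(OS(=O)(=O)c6ccc(C)cc6)c4)Cc5cc(OC)cc-2c5 | intermediate
18 | (8S,9R)-pentamethyl ether ring-E bis(tosylate) of the target | COc1cc(OC)c2c(c1)C[C@H]1c3cc(OC)c(OC)cc3[C@@H](c3ccc(OS(=O)(=O)c4ccc(C)cc4)c(OS(=O)(=O)c4ccc(C)cc4)c3)Cc3cc(OC)cc-2c31 | intermediate
19 | (8S,9R)-pentamethyl ether of the target with free ring-E catechol | COc1cc(OC)c2c(c1)C[C@H]1c3cc(OC)c(OC)cc3[C@@H](c3ccc(O)c(O)c3)Cc3cc(OC)cc-2c31 | intermediate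
20 | CNP0306974.2, (8S,9R)-heptaphenol | Oc1cc(O)c2c(c1)C[C@H]1c3cc(O)c(O)cc3[C@@H](c3ccc(O)c(O)c3)Cc3cc(O)cc-2c31 | target

Total steps: 14. Longest linear sequence: 12 steps (3 → 4 → 5 → 6 → 7 → 11 → 12 → 15 → 16 → 17 → 18 → 19 → 20).

Steps most likely to fail

1. Step 12 (transannular Friedel–Crafts closure). What may go wrong: the C8 cation may be consumed by intermolecular alkylation or by hydride transfer from C9 faster than by the strained transannular attack, or the arene may add to the wrong face of C8. The fallback uses known chemistry and closes the two rings one after the other; it sets out from 11 and comes back at 18. Stille vinylation of the ring-B chloride of 11 under the conditions of step 10 gives the ring-B styrene F1. Cross-metathesis of F1 with an excess of 14 (second-generation Hoveyda–Grubbs catalyst RuCl2(H2IMes)(=CH-C6H4-2-OiPr), CH2Cl2, 40 °C) gives the open-chain E-stilbene with the ring-A bromide F2. CF3SO3H in (CF3)2CHOH/CH2Cl2 then effects the established open-chain Friedel–Crafts closure of the seven-membered ring, ring D attacking C8 through its carbon para to methoxy, and gives the bromo dibenzosuberane F3, expected with the same spatial arrangement at C8 and C9 as in 18. Intramolecular palladium-catalysed direct arylation (Pd(OAc)2, PCy3·HBF4, K2CO3, pivalic acid, DMA, 120 °C) forms the ring A–ring D bond at the less hindered ortho C–H of ring D, which closes ring C and gives 18.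

2. Step 11 (ring-closing metathesis). What may go wrong: intermolecular metathesis to oligomers may outrun closure of the strained eleven-membered ring. The fallback replaces metathesis by reductive carbonyl coupling; it sets out from 16 and comes back at 17. Lemieux–Johnson cleavage of both vinyl groups (OsO4 cat., NaIO4, 2,6-lutidine, dioxane/H2O) gives the dialdehyde F4. Intramolecular McMurry coupling (TiCl4, Zn, pyridine, THF, reflux, slow addition) then closes the same Z-stilbene ring to give 17; this titanium reagent is known to tolerate aryl bromides, which are reduced at potentials similar to those of aryl sulfonates, so the tosylates should survive.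

3. Step 6 (decarboxylative arylation). What may go wrong: 1,2-aryl migration in the primary C10 radical (neophyl-type rearrangement) or slow capture of this β-branched radical at iron would erode the skeleton. The fallback makes the C10–ring D bond by a two-electron enolate arylation and removes the carboxyl group afterwards; it sets out from 6 and comes back at 11. Palladium-catalysed α-arylation of the ester enolate with 3-bromoanisole (LiN(SiMe3)2, Pd(dba)2, P(t-Bu)3, toluene, rt) gives the α-aryl ester F5 as a mixture of C10 epimers. CF3CO2H in CH2Cl2 gives the α-aryl acid F6. Photoredox hydrodecarboxylation (9-mesityl-10-methylacridinium tetrafluoroborate cat., PhSSPh cat., i-Pr2NEt, CF3CH2OH, blue LEDs) then removes the carboxyl group through a benzylic radical that has no driving force for aryl migration and gives 11.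

Further compounds
F1 | step 12 | 4-[(1R)-1-(2-ethenyl-4,5-dimethoxyphenyl)-2-(3-methoxyphenyl)ethyl]-1,2-phenylene bis(4-methylbenzenesulfonate) | COc1cccc(C[C@@H](c2cc(OC)c(OC)cc2C=C)c2ccc(OS(=O)(=O)c3ccc(C)cc3)c(OS(=O)(=O)c3ccc(C)cc3)c2)c1
F2 | step 12 | 4-[(1R)-1-{2-[(E)-2-(2-bromo-3,5-dimethoxyphenyl)ethenyl]-4,5-dimethoxyphenyl}-2-(3-methoxyphenyl)ethyl]-1,2-phenylene bis(4-methylbenzenesulfonate) | COc1cccc(C[C@@H](c2cc(OC)c(OC)cc2/C=C/c2cc(OC)cc(OC)c2Br)c2ccc(OS(=O)(=O)c3ccc(C)cc3)c(OS(=O)(=O)c3ccc(C)cc3)c2)c1
F3 | step 12 | bromo dibenzosuberane: seven-membered ring of C8, ring B, C9, C10 and ring D closed; C8 bears the CH2(2-bromo-3,5-dimethoxyphenyl) group, C9 bears ring E as bis(tosylate); C8 and C9 hydrogens cis | COc1cc(OC)c(Br)c(c1)C[C@H]1c2cc(OC)c(OC)cc2[C@@H](c2ccc(OS(=O)(=O)c3ccc(C)cc3)c(OS(=O)(=O)c3ccc(C)cc3)c2)Cc2cc(OC)ccc21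
F4 | step 11 | 4-[(1R)-1-(2-formyl-4,5-dimethoxyphenyl)-2-(6'-formyl-2',4',5-trimethoxybiphenyl-3-yl)ethyl]-1,2-phenylene bis(4-methylbenzenesulfonate) | COc1cc(-c2c(OC)cc(OC)cc2C=O)cc(C[C@@H](c2cc(OC)c(OC)cc2C=O)c2ccc(OS(=O)(=O)c3ccc(C)cc3)c(OS(=O)(=O)c3ccc(C)cc3)c2)c1
F5 | step 6 | tert-butyl (3R)-3-(2-chloro-4,5-dimethoxyphenyl)-2-(3-methoxyphenyl)-3-[3,4-bis(tosyloxy)phenyl]propanoate, mixture of C2 epimers | COc1cccc(C(C(=O)OC(C)(C)C)[C@@H](c2cc(OC)c(OC)cc2Cl)c2ccc(OS(=O)(=O)c3ccc(C)cc3)c(OS(=O)(=O)c3ccc(C)cc3)c2)c1
F6 | step 6 | (3R)-3-(2-chloro-4,5-dimethoxyphenyl)-2-(3-methoxyphenyl)-3-[3,4-bis(tosyloxy)phenyl]propanoic acid, mixture of C2 epimers | COc1cccc(C(C(=O)O)[C@@H](c2cc(OC)c(OC)cc2Cl)c2ccc(OS(=O)(=O)c3ccc(C)cc3)c(OS(=O)(=O)c3ccc(C)cc3)c2)c1
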